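The cyclopentenone is disconnected at the bond between the spiro carbon and the carbinol carbon C(OH)(CO2Me), read as an aldol bond, and the ester carbon is returned to the carbocycle as a ketone. The precursor is then a racemic 3(2H)-furanone spiro-linked to a dimethoxycyclohexenetrione, made from a flat 6,7-dimethoxyflavone-5,8-quinone by epoxidation and pyranone contraction. The key step exploits the fact that the spiro carbon is both C2 of the furanone ring and the α-carbon of the cyclopentenone ketone: once released it is an aromatic 2-acyl-3-hydroxyfuran. Methanolysis therefore opens the six-membered ring to an achiral keto ester, and a chiral copper catalyst recloses it as the cyclopentenone, setting both quaternary stereocentres.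

Key step: step 8

Assumption: 1 and 6 are taken as catalogue compounds; the flavone locants (O1, C2, C3, C4, C4a, C5 to C8, C8a) are kept for every later compound (in 15, C4a is the spiro carbon, C8 the carbinol carbon, C8a the ester carbon); the R,R ligand is chosen by analogy with pyruvate aldol additions under this catalyst, and its mirror image would be used if the sense of induction proved opposite.

Step 1
Reactants: 1 1,2,3,4-tetramethoxybenzene
Product: 4 2,3,4,5-tetramethoxyphenol, via aryllithium 2 (not isolated), via dimethyl arylboronate 3 (not isolated)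
Conditions: n-BuLi, TMEDA, THF, 0 °C; B(OMe)3, −78 °C to rt; AcOH, 30% H2O2, 0 °C to rt
Reagents that add atoms: n-butyllithium [Li]CCCC (lithium of 2 only); trimethyl borate COB(OC)OC (boron group of 3 only); hydrogen peroxide OO (phenol oxygen of 4)
Why: Methoxy-directed ortho-lithiation can only occur at the two equivalent free ring positions, and borylation followed by peroxide oxidation (1,2-aryl shift from boron to oxygen) should turn the C–Li bond into C–OH in one flask.

Step 2
Reactants: 4 2,3,4,5-tetramethoxyphenol
Product: 5 2-hydroxy-3,4,5,6-tetramethoxyacetophenone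
Conditions: AcOH, BF3·OEt2, 90 °C; then H2O
Reagents that add atoms: acetic acid CC(=O)O
Why: Friedel–Crafts C-acetylation (equivalent to O-acetylation and Fries rearrangement in situ) must go to the single unsubstituted ring carbon, which lies ortho to the hydroxyl, and the chelated ortho-hydroxy ketone should resist further reaction.

Step 3
Reactants: 5 2-hydroxy-3,4,5,6-tetramethoxyacetophenone; 6 4-benzyloxybenzoyl chloride
Product: 8 1-(4-benzyloxyphenyl)-3-(2-hydroxy-3,4,5,6-tetramethoxyphenyl)propane-1,3-dione, via aryl benzoate 7 (not isolated)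
Conditions: pyridine, DMAP (cat.), 0 °C to rt; then KOH (powder), 50 °C; aq. AcOH
Reagents that add atoms: none
Why: O-aroylation of the phenol followed by Baker–Venkataraman rearrangement, in which the acetyl enolate takes the aroyl group from oxygen by an intramolecular Claisen transfer, driven by formation of the stabilised diketone enolate and phenoxide.

Step 4
Reactants: 8 1-(4-benzyloxyphenyl)-3-(2-hydroxy-3,4,5,6-tetramethoxyphenyl)propane-1,3-dione
Product: 9 2-(4-benzyloxyphenyl)-5,6,7,8-tetramethoxy-4H-chromen-4-one (4'-benzyloxy-5,6,7,8-tetramethoxyflavone)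
Conditions: p-TsOH·H2O (cat.), toluene, 110 °C, Dean–Stark
Reagents that add atoms: none
Why: Acid-catalysed cyclodehydration of the ortho-hydroxyaryl 1,3-diketone closes the 4-pyranone by phenol addition to the enolised aroyl carbonyl and loss of water, and the benzyl ether should tolerate catalytic sulfonic acid.

Step 5
Reactants: 9 2-(4-benzyloxyphenyl)-5,6,7,8-tetramethoxy-4H-chromen-4-one
Product: 10 2-(4-benzyloxyphenyl)-6,7-dimethoxy-4H-chromene-4,5,8-trione (the flavone-5,8-quinone)
Conditions: (NH4)2Ce(NO3)6, MeCN/H2O, 0 °C
Reagents that add atoms: water O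
Why: Oxidative demethylation by the tetravalent cerium salt should occur on ring A, by far the most electron-rich arene, where water attacks the radical cation at C5 and C8 with loss of two methanols; the para-quinone is the usual outcome for a 1,4-dimethoxy pair, and the benzyloxyphenyl ring is deactivated by conjugation with the pyranone carbonyl.

Step 6
Reactants: 10 2-(4-benzyloxyphenyl)-6,7-dimethoxy-4H-chromene-4,5,8-trione
Product: 11 racemic 2-(4-benzyloxyphenyl)-4a,8a-epoxy-6,7-dimethoxy-4a,8a-dihydro-4H-chromene-4,5,8-trione (cis-fused oxirane)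
Conditions: t-BuOOH (in decane, 1.0 equiv), DBU (10 mol %), CH2Cl2, −40 to −20 °C; cold silica filtration
Reagents that add atoms: tert-butyl hydroperoxide CC(C)(C)OO
Why: Weitz–Scheffer nucleophilic epoxidation, in which the tert-butylperoxide anion adds to C8a (the β-carbon of both the C4 and the C5 carbonyl) and the 1,3-diketone enolate closes the oxirane from C4a with loss of tert-butoxide, while the C6=C7 bond carries two methoxy donors and is less electrophilic; the oxirane can only be cis-fused, so a single racemic diastereomer is expected.

Step 7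
Reactants: 11 racemic 4a,8a-epoxide of the flavone quinone
Product: 12 racemic 2-(4-benzyloxyphenyl)-8,9-dimethoxy-1-oxaspiro[4.5]deca-2,8-diene-4,6,7,10-tetraone (spiro carbon = C4a, new ketone = C8a)
Conditions: DMAP (10 mol %), CH2Cl2 (anhydrous), 0 °C to rt
Reagents that add atoms: none
Why: Proposed new method: DMAP adds reversibly to C2 of the dihydropyranone (a vinylogous ester), β-elimination releases O1 as the C8a alkoxide of an epoxy hemiketal, this collapses to the C8a ketone with opening of the oxirane, and the freed C4a alkoxide adds back to C2 and expels DMAP to close the 3(2H)-furanone, so that no bond to C4a is broken and the step is a vinylogous O-to-O acyl transfer driven by loss of oxirane strain; the closest known reactions are the rearrangement of enol ester epoxides to α-acyloxy ketones and the amine-triggered ring opening and reclosure of chromones.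

Step 8
Reactants: 12 racemic spiro furanone cyclohexenetrione
Product: 14 methyl (5S,6R)-2-(4-benzyloxyphenyl)-6-hydroxy-7,8-dimethoxy-4,9-dioxo-1-oxaspiro[4.4]nona-2,7-diene-6-carboxylate, via open keto ester 13 (not isolated)
Conditions: Cu(OTf)2 (10 mol %), (R,R)-t-Bu-box (12 mol %), MeOH (3 equiv), CH2Cl2, −40 °C; silica plug, no base
Reagents that add atoms: methanol CO
Why: Proposed new method: the divalent copper Lewis acid activates the C8/C8a vicinal dione, methanol adds to C8a (the MeO–C8a bond forms) and retro-Claisen scission of C4a–C8a releases C4a as the aromatic, acidic 2-acyl-3-hydroxyfuran of achiral 13, so both enantiomers of 12 converge on one intermediate. Furan C2 (C4a) then attacks the copper-chelated ketone C8 of the α-keto ester in a dearomative aldol, a 5-(enolexo)-exo-trig closure that forms the C4a–C8 bond and the cyclopentenone and restores the 3(2H)-furanone. The closest known reactions are the benzilic ester ring contraction of cyclic 1,2-diketones, the Lewis acid retro-Claisen alcoholysis of 1,3-diketones, and Cu(OTf)2/bis(oxazoline) aldol and Friedel–Crafts additions of enols and furans to α-keto esters. The carbinol centre C8 is set by the ligand, whose tert-butyl groups shield one face of the square-planar keto ester chelate (re-face attack with the R,R ligand), and the spiro centre C4a by an open transition state in which the furan 3-OH turns away from the copper-bound developing alkoxide, which places the new OH syn to the furanone ring oxygen and CO2Me syn to the furanone carbonyl. The step needs methanol to attack C8a alone and the catalysed closure to outrun both the uncatalysed one and the retro-aldol; the first follows from C8a being the only ketone that is not a vinylogous ester, the second from the Z-enedione tether that holds the chelated ketone beside C4a, from low temperature and from a non-basic work-up.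

Step 9
Reactants: 14 O-benzyl derivative of the target
Product: 15 methyl (5S,6R)-6-hydroxy-2-(4-hydroxyphenyl)-7,8-dimethoxy-4,9-dioxo-1-oxaspiro[4.4]nona-2,7-diene-6-carboxylate
Conditions: H2 (1 atm), 10% Pd/C, EtOAc, rt
Reagents that add atoms: none
Why: Hydrogenolysis of the aryl benzyl ether over palladium on carbon is neutral, so retro-aldol opening cannot erode the two stereocentres, and both ring alkenes are β-oxygenated vinylogous esters that should resist hydrogenation under these conditions.

Compound list
1 | 1,2,3,4-tetramethoxybenzene | COc1ccc(OC)c(OC)c1OC | starting material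
2 | (2,3,4,5-tetramethoxyphenyl)lithium, formed in the flask | [Li]c1cc(OC)c(OC)c(OC)c1OC | intermediate
3 | dimethyl (2,3,4,5-tetramethoxyphenyl)boronate, formed in the flask (first as its lithium methoxide ate complex) | COB(OC)c1cc(OC)c(OC)c(OC)c1OC | intermediate
4 | 2,3,4,5-tetramethoxyphenol | Oc1cc(OC)c(OC)c(OC)c1OC | intermediate
5 | 2-hydroxy-3,4,5,6-tetramethoxyacetophenone | CC(=O)c1c(O)c(OC)c(OC)c(OC)c1OC | intermediate
6 | 4-benzyloxybenzoyl chloride | O=C(Cl)c1ccc(OCc2ccccc2)cc1 | starting material
7 | 2-acetyl-3,4,5,6-tetramethoxyphenyl 4-benzyloxybenzoate, formed in the flask | CC(=O)c1c(OC(=O)c2ccc(OCc3ccccc3)cc2)c(OC)c(OC)c(OC)c1OC | intermediate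
8 | 1-(4-benzyloxyphenyl)-3-(2-hydroxy-3,4,5,6-tetramethoxyphenyl)propane-1,3-dione | COc1c(O)c(C(=O)CC(=O)c2ccc(OCc3ccccc3)cc2)c(OC)c(OC)c1OC | intermediate
9 | 2-(4-benzyloxyphenyl)-5,6,7,8-tetramethoxy-4H-chromen-4-one | COc1c(OC)c(OC)c2c(c1OC)OC(=CC2=O)c1ccc(OCc3ccccc3)cc1 | intermediate
10 | 2-(4-benzyloxyphenyl)-6,7-dimethoxy-4H-chromene-4,5,8-trione | COC1=C(OC)C(=O)C2=C(C1=O)C(=O)C=C(c1ccc(OCc3ccccc3)cc1)O2 | intermediate
11 | racemic 2-(4-benzyloxyphenyl)-4a,8a-epoxy-6,7-dimethoxy-4a,8a-dihydro-4H-chromene-4,5,8-trione (cis-fused oxirane, one enantiomer drawn) | O=C1C(OC)=C(OC)C(=O)[C@]23O[C@@]13C(=O)C=C(c1ccc(OCc4ccccc4)cc1)O2 | intermediate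
12 | racemic 2-(4-benzyloxyphenyl)-8,9-dimethoxy-1-oxaspiro[4.5]deca-2,8-diene-4,6,7,10-tetraone (one enantiomer drawn) | O=C1C(OC)=C(OC)C(=O)C(=O)[C@@]12OC(c1ccc(OCc3ccccc3)cc1)=CC2=O | intermediate
13 | methyl (Z)-5-[5-(4-benzyloxyphenyl)-3-hydroxyfuran-2-yl]-3,4-dimethoxy-2,5-dioxopent-3-enoate, achiral, formed in the flask | COC(=O)C(=O)/C(OC)=C(OC)\C(=O)c1oc(-c2ccc(OCc3ccccc3)cc2)cc1O | intermediate
14 | methyl (5S,6R)-2-(4-benzyloxyphenyl)-6-hydroxy-7,8-dimethoxy-4,9-dioxo-1-oxaspiro[4.4]nona-2,7-diene-6-carboxylate (OH syn to the furanone ring oxygen) | COC(=O)[C@@]1(O)C(OC)=C(OC)C(=O)[C@]12OC(c1ccc(OCc3ccccc3)cc1)=CC2=O | intermediate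
15 | methyl (5S,6R)-6-hydroxy-2-(4-hydroxyphenyl)-7,8-dimethoxy-4,9-dioxo-1-oxaspiro[4.4]nona-2,7-diene-6-carboxylate | COC(=O)[C@@]1(O)C(OC)=C(OC)C(=O)[C@]12OC(c1ccc(O)cc1)=CC2=O | target

Total step count: 9. Longest linear sequence: 9 steps, from 1 to 15 (6 is bought and enters in step 3).

Steps most likely to fail

Step 8 (Proposed new method). Facial discrimination in the ring closure may be weak, because the copper centre may bind the acidic acylhydroxyfuran instead of the keto ester, or an uncatalysed closure may compete; the aldol may also reverse during isolation. The fallback uses known chemistry and sets out from 12. Catalytic NaOMe in MeOH/CH2Cl2 at −20 °C should effect the ordinary benzilic ester ring contraction and give 14 as a racemate, that is together with its mirror image, methyl (5R,6S)-2-(4-benzyloxyphenyl)-6-hydroxy-7,8-dimethoxy-4,9-dioxo-1-oxaspiro[4.4]nona-2,7-diene-6-carboxylate F1. After an acidic quench the enantiomers would be separated by preparative chromatography on a chiral stationary phase (amylose carbamate, supercritical CO2/MeOH). The route is rejoined at 14.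

Step 7 (Proposed new method). The amine may add at the methoxy-bearing enedione carbons instead of C2, or the last ring closure onto the pyridinium enone (a 5-endo attack) may fail, leaving ring-opened material that degrades. The fallback uses known chemistry and sets out from 11. Hydrolysis with TFA in wet THF at 0 °C, the vinylogous counterpart of the hydrolysis of enol ester epoxides to α-hydroxy ketones, should open pyranone and oxirane to racemic 2-[3-(4-benzyloxyphenyl)-3-oxopropanoyl]-2-hydroxy-5,6-dimethoxycyclohex-5-ene-1,3,4-trione F2. Cyclodehydration of this α'-hydroxy 1,3-diketone with p-TsOH in toluene at 60 °C, the standard entry to 3(2H)-furanones, would then close the spiro ring. The route is rejoined at 12.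

Step 6. The peroxide anion may add at C2 or displace methoxide at C6 or C7 of the quinone, and the base may open the epoxide while oxidant is still present. The fallback masks one quinone carbonyl and sets out from 9.
- Chelation-directed cleavage of the methyl ether peri to the C4 carbonyl (MgBr2·OEt2, MeCN, 60 °C) should give 2-(4-benzyloxyphenyl)-5-hydroxy-6,7,8-trimethoxy-4H-chromen-4-one F3.
- Oxidative dearomatisation with PhI(OAc)2 in MeOH at 0 °C should give the para-quinone monoketal 2-(4-benzyloxyphenyl)-6,7,8,8-tetramethoxy-4H-chromene-4,5(8H)-dione F4, in which ring A keeps a single carbonyl and C6/C7 are far less electrophilic.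
- Nucleophilic epoxidation (t-BuOOH, DBU, CH2Cl2, −20 °C), well established for quinone monoketals, should give racemic 2-(4-benzyloxyphenyl)-4a,8a-epoxy-6,7,8,8-tetramethoxy-4a,8a-dihydro-4H-chromene-4,5(8H)-dione F5.
- Mild ketal hydrolysis (aqueous oxalic acid on silica, CH2Cl2) would rejoin the route at 11.

Further compounds
F1 | step 8 | methyl (5R,6S)-2-(4-benzyloxyphenyl)-6-hydroxy-7,8-dimethoxy-4,9-dioxo-1-oxaspiro[4.4]nona-2,7-diene-6-carboxylate (mirror image of 14, second component of the racemate) | COC(=O)[C@]1(O)C(OC)=C(OC)C(=O)[C@@]12OC(c1ccc(OCc3ccccc3)cc1)=CC2=O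
F2 | step 7 | racemic 2-[3-(4-benzyloxyphenyl)-3-oxopropanoyl]-2-hydroxy-5,6-dimethoxycyclohex-5-ene-1,3,4-trione (one enantiomer drawn) | O=C1C(OC)=C(OC)C(=O)C(=O)[C@]1(O)C(=O)CC(=O)c1ccc(OCc2ccccc2)cc1
F3 | step 6 | 2-(4-benzyloxyphenyl)-5-hydroxy-6,7,8-trimethoxy-4H-chromen-4-one | COc1c(OC)c(O)c2c(c1OC)OC(=CC2=O)c1ccc(OCc3ccccc3)cc1
F4 | step 6 | 2-(4-benzyloxyphenyl)-6,7,8,8-tetramethoxy-4H-chromene-4,5(8H)-dione | COC1=C(OC)C(OC)(OC)C2=C(C1=O)C(=O)C=C(c1ccc(OCc3ccccc3)cc1)O2
F5 | step 6 | racemic 2-(4-benzyloxyphenyl)-4a,8a-epoxy-6,7,8,8-tetramethoxy-4a,8a-dihydro-4H-chromene-4,5(8H)-dione (one enantiomer drawn) | O=C1C(OC)=C(OC)C(OC)(OC)[C@]23O[C@@]13C(=O)C=C(c1ccc(OCc4ccccc4)cc1)O2
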